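**Retrosynthetic overview**

1. Cladonaphchrom B (13) ⇐ benzyl ether 12 ⇐ indanyl hydroperoxide 9. The pyran ring is not closed by a C–O cyclization. It grows from a cyclopentane ring when the aromatic carbon moves from carbon to oxygen (Criegee/Hock-type oxygen insertion) and the resulting oxocarbenium ion is reduced.
2. Enabling feature: in the pyran ring, O1 lies between the aromatic carbon C8a and the methyl-bearing carbon C2. Deleting O1 joins C2 to C8a and gives an indane whose C1 is a tertiary benzylic carbon. Aryl groups migrate readily to electron-poor oxygen, and the O1=C2 cation that results is in a 1,3-relationship to the C4 stereocentre, which steers hydride delivery.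
3. 9 ⇐ tertiary alcohol 8 ⇐ (S)-3-arylindan-1-one 7 (methyl Grignard addition, then OH→OOH exchange).
4. 7 ⇐ chalcone triflate 6 by enantioselective reductive Heck cyclization (sets the future C4) ⇐ Claisen–Schmidt union of acetophenone 4 and naphthaldehyde 2.
5. Ring order: both arenes are bought; cyclopentanone ring (step 5); its one-atom expansion to the pyran ring (step 8).

Key step: step 8

Remark on numbering: chroman O1, C2 (Me), C3, C4 (naphthyl), C4a, C5 (oxygen), C8a; indane C1, C2, C3 (naphthyl), C3a, C4 (OBn), C7a. Indane C1/C2/C3/C3a/C7a become chroman C2/C3/C4/C4a/C8a.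

Assumption: the sense of induction of the (R)-ligand in step 5 is assigned by analogy with simpler 2'-sulfonyloxychalcones. If the cyclization delivers the (R)-indanone, the (S)-ligand is used and nothing else changes.

Assumption: 1,8-dimethoxynaphthalene (1) and 1-(2,3-dihydroxyphenyl)ethanone (3) are taken as commercially available.

**Route**

Step 1
Reactants: 1 1,8-dimethoxynaphthalene
Product: 2 4,5-dimethoxy-1-naphthaldehyde
Conditions: POCl3, DMF, 0 → 60 °C; then H2O
Reagents that add atoms: N,N-dimethylformamide CN(C)C=O; water O
Why: Vilsmeier–Haack formylation, in which the chloroiminium ion should attack the position para to a methoxy group (C4) of the symmetric electron-rich naphthalene, the aldehyde formed being deactivated toward a second formylation.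

Step 2
Reactants: 3 1-(2,3-dihydroxyphenyl)ethanone
Product: 4 1-[3-(benzyloxy)-2-hydroxyphenyl]ethanone
Conditions: NaH (2.1 equiv), DMSO, 20 °C; BnBr (1.0 equiv); then 1 M HCl
Reagents that add atoms: benzyl bromide BrCc1ccccc1
Why: Williamson etherification of the catechol dianion, in which the 3-oxide (neither conjugated with nor chelated by the acetyl group) is the more nucleophilic site, so one equivalent of benzyl bromide should alkylate O3 and leave the 2-OH free for step 4.

Step 3
Reactants: 4 1-[3-(benzyloxy)-2-hydroxyphenyl]ethanone; 2 4,5-dimethoxy-1-naphthaldehyde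
Product: 5 (E)-1-[3-(benzyloxy)-2-hydroxyphenyl]-3-(4,5-dimethoxynaphthalen-1-yl)prop-2-en-1-one
Conditions: KOH, EtOH, 20 °C; then 1 M HCl
Reagents that add atoms: none
Why: Claisen–Schmidt aldol condensation, in which only the ketone is enolizable, E1cB dehydration gives the conjugated (E)-enone, and the 2'-phenoxide should not cyclize onto the electron-rich, weakly electrophilic enone.

Step 4
Reactants: 5 (E)-1-[3-(benzyloxy)-2-hydroxyphenyl]-3-(4,5-dimethoxynaphthalen-1-yl)prop-2-en-1-one
Product: 6 2-(benzyloxy)-6-[(2E)-3-(4,5-dimethoxynaphthalen-1-yl)prop-2-enoyl]phenyl trifluoromethanesulfonate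
Conditions: Tf2O, pyridine, CH2Cl2, −20 → 0 °C
Reagents that add atoms: trifluoromethanesulfonic anhydride O=S(=O)(OS(=O)(=O)C(F)(F)F)C(F)(F)F
Why: standard O-triflation of a phenol, which turns the chelated 2'-OH into the leaving group needed for oxidative addition.

Step 5
Reactants: 6 2-(benzyloxy)-6-[(2E)-3-(4,5-dimethoxynaphthalen-1-yl)prop-2-enoyl]phenyl trifluoromethanesulfonate
Product: 7 (S)-4-(benzyloxy)-3-(4,5-dimethoxynaphthalen-1-yl)-2,3-dihydro-1H-inden-1-one
Conditions: Pd(OAc)2 (5 mol %), (R)-2,2'-bis[bis(3,5-dimethylphenyl)phosphino]-6,6'-dimethoxy-1,1'-biphenyl (7.5 mol %), HCO2Na, DMF, 80 °C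
Reagents that add atoms: none
Why: enantioselective intramolecular reductive Heck reaction (the known route from 2'-sulfonyloxychalcones to 3-arylindan-1-ones), in which the aryl triflate adds oxidatively to zerovalent palladium, the aryl–palladium bond adds to the enone β-carbon inside the chiral bisphosphine pocket (this sets C3 as S), and formate reduces the palladium enolate with loss of CO2, closing the cyclopentanone ring.

Step 6
Reactants: 7 (S)-4-(benzyloxy)-3-(4,5-dimethoxynaphthalen-1-yl)-2,3-dihydro-1H-inden-1-one
Product: 8 (3S)-4-(benzyloxy)-3-(4,5-dimethoxynaphthalen-1-yl)-1-methyl-2,3-dihydro-1H-inden-1-ol (both C1 epimers)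
Conditions: MeMgBr, THF, −20 → 0 °C; then H2O
Reagents that add atoms: methylmagnesium bromide C[Mg]Br
Why: Grignard 1,2-addition to the aryl ketone, where the configuration of the new carbinol carbon is irrelevant because C1 becomes trigonal again in step 8, and C3 (β to the carbonyl) cannot epimerize under these conditions.

Step 7
Reactants: 8 (3S)-4-(benzyloxy)-3-(4,5-dimethoxynaphthalen-1-yl)-1-methyl-2,3-dihydro-1H-inden-1-ol
Product: 9 (3S)-4-(benzyloxy)-3-(4,5-dimethoxynaphthalen-1-yl)-1-methyl-2,3-dihydro-1H-inden-1-yl hydroperoxide (both C1 epimers)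
Conditions: H2O2 (50% aq., large excess), H2SO4 (cat.), Et2O, 0 °C
Reagents that add atoms: hydrogen peroxide OO
Why: acid-catalysed SN1 exchange of a tertiary benzylic hydroxyl for hydroperoxyl (the standard preparation of tertiary benzylic hydroperoxides), in which the 1-methylindan-1-yl cation is captured by the large excess of the alpha-nucleophile H2O2 and the O–O bond should stay intact in cold dilute acid.

Step 8
Reactants: 9 (3S)-4-(benzyloxy)-3-(4,5-dimethoxynaphthalen-1-yl)-1-methyl-2,3-dihydro-1H-inden-1-yl hydroperoxide
Product: 12 (2S,4S)-5-(benzyloxy)-4-(4,5-dimethoxynaphthalen-1-yl)-2-methylchromane, via peroxy trifluoroacetate 10 (not isolated), via oxocarbenium trifluoroacetate 11 (not isolated)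
Conditions: Et3SiH (6 equiv), TFAA (1.2 equiv), CH2Cl2, −40 → 0 °C; then TFA (5 equiv), 0 → 20 °C
Reagents that add atoms: none
Why: Trifluoroacetylation of the hydroperoxy group gives perester 10, whose O–O bond ionizes with synchronous 1,2-shift of the aromatic carbon C7a from C1 to the proximal oxygen (Criegee rearrangement, the perester form of the Hock rearrangement and the known way in which indanyl and tetralinyl hydroperoxides are ring-expanded to chroman and benzoxepane oxocarbenium ions); both C1 epimers of 9 converge on the same cation. The pyran ring is therefore not closed by a cyclization but arises by expansion of the five-membered carbocycle through a three-centre bridged (spiro-arenium) transition state that inserts the oxygen between C7a and C1 and delivers the 2-methylchroman-2-ylium ion pair 11. Aryl migrates in preference to the ring CH2 or the methyl group because of its much higher migratory aptitude toward electron-deficient oxygen, and the acylation makes trifluoroacetate the leaving group on the distal oxygen so that O–O heterolysis should outrun ionization of the tertiary benzylic C–O bond, which the silane would otherwise turn into the deoxygenated indane. The new stereocentre C2 is set by hydride transfer from Et3SiH to C2 of 11 (ionic hydrogenation of a cyclic oxocarbenium ion, as in the silane reduction of lactols and ketals): the half-chair with the C4 naphthyl group pseudo-equatorial is attacked along the pseudo-axial trajectory on the face anti to that group, while attack syn to it would meet the naphthyl group in a 1,3-diaxial fashion, so hydrogen should enter trans and methyl end up cis to the naphthyl group, giving (2S,4S). C4 keeps its configuration because no cation, anion or radical is formed at that carbon at any point. The silane is present in excess from the start so that 11 should be reduced faster than it can be arylated at C2 by the electron-rich peri carbon (C8) of the naphthalene or lose a proton to the enol ether.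

Step 9
Reactants: 12 (2S,4S)-5-(benzyloxy)-4-(4,5-dimethoxynaphthalen-1-yl)-2-methylchromane
Product: 13 (2S,4S)-4-(4,5-dimethoxynaphthalen-1-yl)-2-methylchroman-5-ol (Cladonaphchrom B)
Conditions: H2 (1 atm), Pd/C, EtOAc/EtOH, 20 °C
Reagents that add atoms: none
Why: hydrogenolysis of the benzyl aryl ether over Pd/C, under which the alkyl aryl ether O1–C2, the methoxy groups, the naphthalene ring and both stereocentres should be inert.

**Compound list**

1 | 1,8-dimethoxynaphthalene | COc1cccc2cccc(OC)c12 | starting material
2 | 4,5-dimethoxy-1-naphthaldehyde | COc1cccc2c(C=O)ccc(OC)c12 | intermediate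
3 | 1-(2,3-dihydroxyphenyl)ethanone | CC(=O)c1cccc(O)c1O | starting material
4 | 1-[3-(benzyloxy)-2-hydroxyphenyl]ethanone | CC(=O)c1cccc(OCc2ccccc2)c1O | intermediate
5 | (E)-1-[3-(benzyloxy)-2-hydroxyphenyl]-3-(4,5-dimethoxynaphthalen-1-yl)prop-2-en-1-one | COc1cccc2c(/C=C/C(=O)c3cccc(OCc4ccccc4)c3O)ccc(OC)c12 | intermediate
6 | 2-(benzyloxy)-6-[(2E)-3-(4,5-dimethoxynaphthalen-1-yl)prop-2-enoyl]phenyl trifluoromethanesulfonate | COc1cccc2c(/C=C/C(=O)c3cccc(OCc4ccccc4)c3OS(=O)(=O)C(F)(F)F)ccc(OC)c12 | intermediate
7 | (S)-4-(benzyloxy)-3-(4,5-dimethoxynaphthalen-1-yl)-2,3-dihydro-1H-inden-1-one | COc1cccc2c([C@@H]3CC(=O)c4cccc(OCc5ccccc5)c43)ccc(OC)c12 | intermediate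
8 | (3S)-4-(benzyloxy)-3-(4,5-dimethoxynaphthalen-1-yl)-1-methyl-2,3-dihydro-1H-inden-1-ol, both C1 epimers | COc1cccc2c([C@@H]3CC(C)(O)c4cccc(OCc5ccccc5)c43)ccc(OC)c12 | intermediate
9 | (3S)-4-(benzyloxy)-3-(4,5-dimethoxynaphthalen-1-yl)-1-methyl-2,3-dihydro-1H-inden-1-yl hydroperoxide, both C1 epimers | COc1cccc2c([C@@H]3CC(C)(OO)c4cccc(OCc5ccccc5)c43)ccc(OC)c12 | intermediate
10 | (3S)-4-(benzyloxy)-3-(4,5-dimethoxynaphthalen-1-yl)-1-methyl-2,3-dihydro-1H-inden-1-yl peroxytrifluoroacetate | COc1cccc2c([C@@H]3CC(C)(OOC(=O)C(F)(F)F)c4cccc(OCc5ccccc5)c43)ccc(OC)c12 | intermediate (not isolated)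
11 | (4S)-5-(benzyloxy)-4-(4,5-dimethoxynaphthalen-1-yl)-2-methyl-3,4-dihydrochromen-1-ium trifluoroacetate (O1=C2 oxocarbenium ion pair) | COc1cccc2c([C@@H]3CC(C)=[O+]c4cccc(OCc5ccccc5)c43)ccc(OC)c12.[O-]C(=O)C(F)(F)F | intermediate (not isolated)
12 | (2S,4S)-5-(benzyloxy)-4-(4,5-dimethoxynaphthalen-1-yl)-2-methylchromane | COc1cccc2c([C@@H]3C[C@H](C)Oc4cccc(OCc5ccccc5)c43)ccc(OC)c12 | intermediate
13 | (2S,4S)-4-(4,5-dimethoxynaphthalen-1-yl)-2-methylchroman-5-ol, Cladonaphchrom B | COc1cccc2c([C@@H]3C[C@H](C)Oc4cccc(O)c43)ccc(OC)c12 | target

**Step count and risks**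

Total step count: 9. Longest linear sequence: 8 steps (3 → 13 through steps 2–9; the branch 1 → 2 joins at step 3).

Steps most likely to fail:

Step 8. Three processes could spoil it. The tertiary benzylic C–O bond of 9 or 10 could ionize ahead of O–O heterolysis and be captured by the silane, with loss of the peroxide oxygen. The oxocarbenium carbon could be arylated by the peri position of the naphthalene before hydride arrives. The hydride transfer could show insufficient facial discrimination. The fallback sets out from 9 and comes back to the route at 12. The rearrangement is run without silane under buffered conditions (TFAA 1.05 equiv, 2,6-lutidine, CH2Cl2, −40 °C), so that the ion pair is quenched at once by loss of a C3 proton. The neutral enol ether (S)-5-(benzyloxy)-4-(4,5-dimethoxynaphthalen-1-yl)-2-methyl-4H-chromene F1 is isolated. C2 is then set by heterogeneous hydrogenation (H2, Pd/C, EtOAc, 20 °C) instead of ionic hydride transfer: hydrogen should be delivered to C2=C3 from the catalyst surface on the face opposite the C4 naphthyl group, giving 12. If the hydrogenation is simply continued, the benzyl ether is cleaved as in step 9.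

Step 5. The doubly ortho-substituted triflate could give low enantio-induction, the arylpalladium species could be captured by hydride before it adds to the enone, or a C–H bond of the neighbouring benzyl group could be arylated. The fallback sets out from 6 and comes back at 7. Miyaura borylation (B2pin2, Pd(dppf)Cl2, KOAc, dioxane, 80 °C) should give (E)-1-[3-(benzyloxy)-2-(4,4,5,5-tetramethyl-1,3,2-dioxaborolan-2-yl)phenyl]-3-(4,5-dimethoxynaphthalen-1-yl)prop-2-en-1-one F2. Rhodium-catalysed asymmetric intramolecular 1,4-addition ([Rh(C2H4)2Cl]2, (R)-MonoPhos, aq. K3PO4, toluene, 60–80 °C) then closes the ring to 7. This is the known route from 2'-borylchalcones to 3-arylindan-1-ones, and it forms the C–C bond by aryl–rhodium addition and protonation, with no hydride source present.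

Step 7. The tertiary cation could lose a proton to the indene faster than H2O2 captures it, the cation could be captured by the naphthalene ring, or H2O2 could oxidize the naphthalene under acid. The fallback sets out from 7, comes back at 9, and forms no cation. Wittig methylenation (Ph3PCH3Br, KOtBu, THF, 0 → 20 °C) should give (S)-4-(benzyloxy)-3-(4,5-dimethoxynaphthalen-1-yl)-1-methylidene-2,3-dihydro-1H-indene F3. Cobalt-catalysed hydrosilylperoxidation (Isayama–Mukaiyama conditions: Co(acac)2 cat., O2, Et3SiH, 1,2-dichloroethane, 20 °C) transfers a hydrogen atom to the methylidene carbon, and the tertiary benzylic radical is trapped by O2. This should give (3S)-4-(benzyloxy)-3-(4,5-dimethoxynaphthalen-1-yl)-1-methyl-2,3-dihydro-1H-inden-1-yl triethylsilyl peroxide F4. Removal of the silyl group (K2CO3, MeOH, 0 °C) gives 9.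

Further compounds
F1 | step 8 | (S)-5-(benzyloxy)-4-(4,5-dimethoxynaphthalen-1-yl)-2-methyl-4H-chromene | COc1cccc2c([C@@H]3C=C(C)Oc4cccc(OCc5ccccc5)c43)ccc(OC)c12
F2 | step 5 | (E)-1-[3-(benzyloxy)-2-(4,4,5,5-tetramethyl-1,3,2-dioxaborolan-2-yl)phenyl]-3-(4,5-dimethoxynaphthalen-1-yl)prop-2-en-1-one | COc1cccc2c(/C=C/C(=O)c3cccc(OCc4ccccc4)c3B5OC(C)(C)C(C)(C)O5)ccc(OC)c12
F3 | step 7 | (S)-4-(benzyloxy)-3-(4,5-dimethoxynaphthalen-1-yl)-1-methylidene-2,3-dihydro-1H-indene | COc1cccc2c([C@@H]3CC(=C)c4cccc(OCc5ccccc5)c43)ccc(OC)c12
F4 | step 7 | (3S)-4-(benzyloxy)-3-(4,5-dimethoxynaphthalen-1-yl)-1-methyl-2,3-dihydro-1H-inden-1-yl triethylsilyl peroxide | COc1cccc2c([C@@H]3CC(C)(OO[Si](CC)(CC)CC)c4cccc(OCc5ccccc5)c43)ccc(OC)c12
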